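Ring A = guaiacyl ring; bicycle B = the dihydrobenzofuran carrying ring A (O1, C2, C3, C3a–C7a; C9 = CH2O on C3); bicycle C = the second dihydrobenzofuran (primed locants; C9' = CH2O on C3').
Retrosynthetic cuts: the two silyl ethers and the C5' propenol chain (back to an aryl aldehyde), then C3'–C3a' and the C2'–O(aryl) bond of bicycle C; the same cuts at C5, C3–C3a and C2–O of bicycle B lead to vanillin, a two-carbon ylide and twice the bromophenol made from 5-bromovanillin.
Enabling feature: in the furan ring of bicycle C (O1', C2', C3', C3a', C7a') C3' carries C9'H2OH and is bonded to arene carbon C3a', ortho to O1'; this is what an aryl anion at C3a' leaves when it opens a C3'–C9' oxirane attached to the ether carbon C2' (bicycle B shows the same pattern at C3, C3a, C9).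
Forward order: ring A cinnamyl alcohol → epoxy alcohol → aryl ether diol → terminal epoxide → anionic closure of the furan ring of B; aldehyde release, chain extension and a second identical cycle close the furan ring of C; a last chain extension and desilylation give the target.
Stereochemistry: each trans pair (C2/C3, C2'/C3') comes from one Sharpless epoxidation with D-(−)-tartrate; the aryloxide inverts the benzylic carbon (→ C2, C2'), the aryllithium inverts the oxirane carbon (→ C3, C3'), giving (2R,3S) twice; the (E)-alkene comes from the stabilised ylide.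

Key step: step 16

Remark: D-(−)-tartrate is taken to give the (2R,3R)-3-aryl-2,3-epoxy alcohol from an (E)-cinnamyl alcohol, as the usual mnemonic of the Sharpless epoxidation predicts.

Abbreviations used in names: ArA = 3-methoxy-4-(triisopropylsilyloxy)phenyl; ArBr = 2-bromo-4-(1,3-dioxolan-2-yl)-6-methoxyphenyl; BF = (2R,3S)-3-[(tert-butyldimethylsilyloxy)methyl]-7-methoxy-2-(ArA)-2,3-dihydro-1-benzofuran-5-yl.

Step 1
Reactants: 1 5-bromovanillin (3-bromo-4-hydroxy-5-methoxybenzaldehyde)
Product: 2 2-bromo-4-(1,3-dioxolan-2-yl)-6-methoxyphenol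
Conditions: HOCH2CH2OH (3 equiv), TsOH·H2O (2 mol%), toluene, reflux, Dean–Stark; Et3N quench
Reagents that add atoms: ethylene glycol, OCCO
Why: acid-catalysed acetalisation with azeotropic removal of water masks the aldehyde against the later alkyllithium steps and leaves the phenol free as the nucleophile for steps 6 and 14.

Step 2
Reactants: 3 vanillin (4-hydroxy-3-methoxybenzaldehyde)
Product: 4 3-methoxy-4-(triisopropylsilyloxy)benzaldehyde
Conditions: i-Pr3SiCl (1.2 equiv), imidazole (2.5 equiv), DMF, rt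
Reagents that add atoms: chlorotriisopropylsilane, CC(C)[Si](Cl)(C(C)C)C(C)C
Why: imidazole-promoted silylation gives a hindered aryl silyl ether that should survive ylide, hydride, carbonate, NaH and alkyllithium conditions and leave with fluoride in step 20.

Step 3
Reactants: 4 3-methoxy-4-(triisopropylsilyloxy)benzaldehyde; 5 ethyl (triphenylphosphoranylidene)acetate
Product: 6 ethyl (E)-3-(ArA)prop-2-enoate
Conditions: toluene, 80 °C
Reagents that add atoms: none
Why: Wittig olefination with a stabilised ylide should give the (E)-enoate selectively and needs no added base.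

Step 4
Reactants: 6 ethyl (E)-3-(ArA)prop-2-enoate
Product: 7 (E)-3-(ArA)prop-2-en-1-ol
Conditions: i-Bu2AlH (2.5 equiv), CH2Cl2, −78 °C; aq KNaC4H4O6 (potassium sodium tartrate)
Reagents that add atoms: none
Why: 1,2-reduction of the conjugated ester by i-Bu2AlH at low temperature gives the (E)-allylic alcohol without touching the C=C bond.

Step 5
Reactants: 7 (E)-3-(ArA)prop-2-en-1-ol
Product: 8 [(2R,3R)-3-(ArA)oxiran-2-yl]methanol
Conditions: Ti(OiPr)4 (10 mol%), D-(−)-diisopropyl tartrate (13 mol%), t-BuOOH (2 equiv), 4 Å molecular sieves, CH2Cl2, −25 °C; cold aq NaOH/NaCl work-up, product used at once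
Reagents that add atoms: tert-butyl hydroperoxide, CC(C)(C)OO
Why: Sharpless asymmetric epoxidation, in which the titanium tartrate complex binds the allylic alcohol and delivers the peroxide oxygen to one alkene face, so that D-(−)-tartrate should give the (2R,3R)-epoxide that carries both future centres C2 and C3.

Step 6
Reactants: 8 [(2R,3R)-3-(ArA)oxiran-2-yl]methanol; 2 2-bromo-4-(1,3-dioxolan-2-yl)-6-methoxyphenol
Product: 9 (2R,3S)-3-(ArBr-oxy)-3-(ArA)propane-1,2-diol (erythro)
Conditions: 2 (1.5 equiv), K2CO3 (0.5 equiv), DMF, 60 °C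
Reagents that add atoms: none
Why: base-mediated SN2 opening of a 3-aryl-2,3-epoxy alcohol by an aryloxide occurs at the benzylic carbon with inversion, which sets the (S)-configured ether carbon (the later C2) and leaves the (R)-carbinol carbon untouched.

Step 7
Reactants: 9 (2R,3S)-3-(ArBr-oxy)-3-(ArA)propane-1,2-diol
Product: 11 (2R)-2-[(S)-(ArBr-oxy)(ArA)methyl]oxirane, via primary tosylate 10 (not isolated)
Conditions: NaH (2.5 equiv), 1-(p-toluenesulfonyl)imidazole (1.1 equiv), THF, 0 °C → rt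
Reagents that add atoms: none
Why: selective sulfonylation of the primary alkoxide followed by intramolecular Williamson displacement (3-exo-tet) by the secondary alkoxide gives the terminal epoxide with retention at the carbinol carbon, because its C–O bond is not broken.

Step 8
Reactants: 11 (2R)-2-[(S)-(ArBr-oxy)(ArA)methyl]oxirane
Product: 13 [(2R,3S)-5-(1,3-dioxolan-2-yl)-7-methoxy-2-(ArA)-2,3-dihydro-1-benzofuran-3-yl]methanol, via aryllithium 12 (not isolated)
Conditions: n-BuLi (1.1 equiv), THF, −78 °C, then −78 → 0 °C; H2O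
Reagents that add atoms: none
Why: bromine–lithium exchange followed by Parham-type 5-exo-tet attack of the aryllithium on the adjacent oxirane carbon with inversion closes the furan ring of bicycle B and places C9H2OH trans to the C2 aryl group, as discussed for step 16.

Step 9
Reactants: 13 [(2R,3S)-5-(1,3-dioxolan-2-yl)-7-methoxy-2-(ArA)-2,3-dihydro-1-benzofuran-3-yl]methanol
Product: 14 (2R,3S)-3-(hydroxymethyl)-7-methoxy-2-(ArA)-2,3-dihydro-1-benzofuran-5-carbaldehyde
Conditions: pyridinium p-toluenesulfonate (0.2 equiv), acetone–H2O 10:1, rt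
Reagents that add atoms: water, O
Why: acid-catalysed hydrolysis of the electron-rich aryl dioxolane proceeds under conditions mild enough to spare the aryl silyl ether and the benzylic ether of the dihydrobenzofuran.

Step 10
Reactants: 14 (2R,3S)-3-(hydroxymethyl)-7-methoxy-2-(ArA)-2,3-dihydro-1-benzofuran-5-carbaldehyde
Product: 15 (2R,3S)-3-[(tert-butyldimethylsilyloxy)methyl]-7-methoxy-2-(ArA)-2,3-dihydro-1-benzofuran-5-carbaldehyde (BF–CHO)
Conditions: t-BuMe2SiCl (1.2 equiv), imidazole (2.5 equiv), CH2Cl2, rt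
Reagents that add atoms: tert-butyldimethylsilyl chloride, CC(C)(C)[Si](C)(C)Cl
Why: imidazole-promoted silylation caps the only hydroxyl group, so that the glycol formed in step 14 is the only diol present when the second epoxide is closed.

Step 11
Reactants: 15 BF–CHO; 5 ethyl (triphenylphosphoranylidene)acetate
Product: 16 ethyl (E)-3-(BF)prop-2-enoate
Conditions: toluene, 80 °C
Reagents that add atoms: none
Why: Wittig olefination with the stabilised ylide should again give the (E)-enoate and is neutral towards both silyl ethers.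

Step 12
Reactants: 16 ethyl (E)-3-(BF)prop-2-enoate
Product: 17 (E)-3-(BF)prop-2-en-1-ol
Conditions: i-Bu2AlH (2.5 equiv), CH2Cl2, −78 °C; aq KNaC4H4O6 (potassium sodium tartrate)
Reagents that add atoms: none
Why: 1,2-reduction of the conjugated ester by i-Bu2AlH gives the (E)-allylic alcohol needed for the second directed epoxidation.

Step 13
Reactants: 17 (E)-3-(BF)prop-2-en-1-ol
Product: 18 [(2R,3R)-3-(BF)oxiran-2-yl]methanol
Conditions: Ti(OiPr)4 (10 mol%), D-(−)-diisopropyl tartrate (13 mol%), t-BuOOH (2 equiv), 4 Å molecular sieves, CH2Cl2, −25 °C; cold aq NaOH/NaCl work-up, product used at once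
Reagents that add atoms: tert-butyl hydroperoxide, CC(C)(C)OO
Why: Sharpless asymmetric epoxidation under reagent control, the remote centres of bicycle B being too far away to matter, should give the (2R,3R)-epoxide that carries the future centres C2' and C3'.

Step 14
Reactants: 18 [(2R,3R)-3-(BF)oxiran-2-yl]methanol; 2 2-bromo-4-(1,3-dioxolan-2-yl)-6-methoxyphenol
Product: 19 (2R,3S)-3-(ArBr-oxy)-3-(BF)propane-1,2-diol (erythro)
Conditions: 2 (1.5 equiv), K2CO3 (0.5 equiv), DMF, 60 °C
Reagents that add atoms: none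
Why: base-mediated SN2 opening of the 3-aryl-2,3-epoxy alcohol by the aryloxide at the benzylic carbon with inversion sets the (S)-configured ether carbon (the later C2') and keeps the (R)-carbinol carbon.

Step 15
Reactants: 19 (2R,3S)-3-(ArBr-oxy)-3-(BF)propane-1,2-diol
Product: 21 (2R)-2-[(S)-(ArBr-oxy)(BF)methyl]oxirane, via primary tosylate 20 (not isolated)
Conditions: NaH (2.5 equiv), 1-(p-toluenesulfonyl)imidazole (1.1 equiv), THF, 0 °C → rt
Reagents that add atoms: none
Why: selective primary sulfonylation and intramolecular Williamson closure (3-exo-tet) give the terminal epoxide with retention at the carbinol carbon, so the erythro relationship of the diol is carried into the epoxide.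

Step 16
Reactants: 21 (2R)-2-[(S)-(ArBr-oxy)(BF)methyl]oxirane
Product: 23 [(2R,3S)-2-(BF)-5-(1,3-dioxolan-2-yl)-7-methoxy-2,3-dihydro-1-benzofuran-3-yl]methanol, via aryllithium 22 (not isolated)
Conditions: n-BuLi (1.1 equiv), THF, −78 °C, 20 min, then −78 → 0 °C; H2O
Reagents that add atoms: none
Why: n-BuLi exchanges the bromine ortho to the ether oxygen at −78 °C much faster than it adds to the oxirane or removes a proton, and on warming the aryllithium 22 (carbanion at C3a') attacks the oxirane carbon C3' from the face opposite its C–O bond, the oxygen leaving on C9' as a lithium alkoxide that water turns into the free CH2OH. The closest known reaction type is the Parham-type anionic cyclisation of ortho-lithiated aryl oxiranylmethyl ethers to 3-(hydroxymethyl)-2,3-dihydrobenzofurans. The furan ring of bicycle C (O1'–C2'–C3'–C3a'–C7a') closes in the 5-exo-tet mode, the breaking C–O bond lying outside the new ring. C3' is the only new stereocentre and is set by the substrate: SN2 attack inverts the (R)-oxirane carbon fixed in steps 13–15, and because C2' is not touched the C2' aryl group and C9'H2OH end up trans, that is (2'R,3'S). The step needs exo attack at the more substituted oxirane carbon instead of 6-endo attack at C9'H2, and cyclisation instead of proton transfer from the C2'–H; the five-membered transition state offers the better backside alignment for an unassisted lithium carbanion (no Lewis acid is added, since that would favour endo opening), and generating the anion at −78 °C and warming slowly should keep the intramolecular opening ahead of deprotonation. The dioxolane and both silyl ethers are inert to the alkyllithium at these temperatures.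

Step 17
Reactants: 23 [(2R,3S)-2-(BF)-5-(1,3-dioxolan-2-yl)-7-methoxy-2,3-dihydro-1-benzofuran-3-yl]methanol
Product: 24 (2R,3S)-2-(BF)-3-(hydroxymethyl)-7-methoxy-2,3-dihydro-1-benzofuran-5-carbaldehyde
Conditions: pyridinium p-toluenesulfonate (0.2 equiv), acetone–H2O 10:1, rt
Reagents that add atoms: water, O
Why: acid-catalysed acetal hydrolysis in wet acetone is fast for this electron-rich aryl dioxolane and should leave the primary alkyl silyl ether and the aryl silyl ether in place.

Step 18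
Reactants: 24 (2R,3S)-2-(BF)-3-(hydroxymethyl)-7-methoxy-2,3-dihydro-1-benzofuran-5-carbaldehyde; 5 ethyl (triphenylphosphoranylidene)acetate
Product: 25 ethyl (E)-3-[(2R,3S)-2-(BF)-3-(hydroxymethyl)-7-methoxy-2,3-dihydro-1-benzofuran-5-yl]prop-2-enoate
Conditions: toluene, 80 °C
Reagents that add atoms: none
Why: Wittig olefination with the neutral stabilised ylide tolerates the free primary hydroxyl group and should give the (E)-enoate.

Step 19
Reactants: 25 ethyl (E)-3-[(2R,3S)-2-(BF)-3-(hydroxymethyl)-7-methoxy-2,3-dihydro-1-benzofuran-5-yl]prop-2-enoate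
Product: 26 (E)-3-[(2R,3S)-2-(BF)-3-(hydroxymethyl)-7-methoxy-2,3-dihydro-1-benzofuran-5-yl]prop-2-en-1-ol
Conditions: i-Bu2AlH (4 equiv), CH2Cl2–THF, −78 → −40 °C; aq KNaC4H4O6 (potassium sodium tartrate)
Reagents that add atoms: none
Why: 1,2-reduction of the conjugated ester by i-Bu2AlH, with one extra equivalent consumed by the free hydroxyl group, gives the (E)-allylic alcohol of the side chain.

Step 20
Reactants: 26 (E)-3-[(2R,3S)-2-(BF)-3-(hydroxymethyl)-7-methoxy-2,3-dihydro-1-benzofuran-5-yl]prop-2-en-1-ol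
Product: 27 (E)-3-[(2R,3S)-3-(hydroxymethyl)-2-[(2R,3S)-2-(4-hydroxy-3-methoxyphenyl)-3-(hydroxymethyl)-7-methoxy-2,3-dihydro-1-benzofuran-5-yl]-7-methoxy-2,3-dihydro-1-benzofuran-5-yl]prop-2-en-1-ol (CNP0250921.1)
Conditions: Bu4NF (3 equiv), AcOH (3 equiv), THF, 0 °C → rt
Reagents that add atoms: none
Why: fluoride-induced cleavage of the Si–O bonds (desilylation) removes the alkyl and the aryl silyl ether in one operation, the acetic acid buffer keeping the phenol and the cinnamyl alcohol away from strongly basic conditions.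

Compound list
1 | 5-bromovanillin (3-bromo-4-hydroxy-5-methoxybenzaldehyde) | COc1cc(C=O)cc(Br)c1O | starting material
2 | 2-bromo-4-(1,3-dioxolan-2-yl)-6-methoxyphenol | COc1cc(C2OCCO2)cc(Br)c1O | intermediate
3 | vanillin (4-hydroxy-3-methoxybenzaldehyde) | COc1cc(C=O)ccc1O | starting material
4 | 3-methoxy-4-(triisopropylsilyloxy)benzaldehyde | COc1cc(C=O)ccc1O[Si](C(C)C)(C(C)C)C(C)C | intermediate
5 | ethyl (triphenylphosphoranylidene)acetate | CCOC(=O)C=P(c1ccccc1)(c1ccccc1)c1ccccc1 | starting material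
6 | ethyl (E)-3-[3-methoxy-4-(triisopropylsilyloxy)phenyl]prop-2-enoate | COc1cc(/C=C/C(=O)OCC)ccc1O[Si](C(C)C)(C(C)C)C(C)C | intermediate
7 | (E)-3-[3-methoxy-4-(triisopropylsilyloxy)phenyl]prop-2-en-1-ol | COc1cc(/C=C/CO)ccc1O[Si](C(C)C)(C(C)C)C(C)C | intermediate
8 | [(2R,3R)-3-[3-methoxy-4-(triisopropylsilyloxy)phenyl]oxiran-2-yl]methanol | COc1cc([C@H]2O[C@@H]2CO)ccc1O[Si](C(C)C)(C(C)C)C(C)C | intermediate
9 | (2R,3S)-3-[2-bromo-4-(1,3-dioxolan-2-yl)-6-methoxyphenoxy]-3-[3-methoxy-4-(triisopropylsilyloxy)phenyl]propane-1,2-diol | COc1cc([C@H](Oc2c(OC)cc(C3OCCO3)cc2Br)[C@H](O)CO)ccc1O[Si](C(C)C)(C(C)C)C(C)C | intermediate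
10 | (2R,3S)-3-[2-bromo-4-(1,3-dioxolan-2-yl)-6-methoxyphenoxy]-2-hydroxy-3-[3-methoxy-4-(triisopropylsilyloxy)phenyl]propyl 4-methylbenzenesulfonate (sodium alkoxide in the flask) | COc1cc([C@H](Oc2c(OC)cc(C3OCCO3)cc2Br)[C@H](O)COS(=O)(=O)c2ccc(C)cc2)ccc1O[Si](C(C)C)(C(C)C)C(C)C | intermediate
11 | (2R)-2-[(S)-[2-bromo-4-(1,3-dioxolan-2-yl)-6-methoxyphenoxy][3-methoxy-4-(triisopropylsilyloxy)phenyl]methyl]oxirane | COc1cc([C@H](Oc2c(OC)cc(C3OCCO3)cc2Br)[C@H]2CO2)ccc1O[Si](C(C)C)(C(C)C)C(C)C | intermediate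
12 | aryllithium of 11 (lithium in place of bromine) | COc1cc([C@H](Oc2c(OC)cc(C3OCCO3)cc2[Li])[C@H]2CO2)ccc1O[Si](C(C)C)(C(C)C)C(C)C | intermediate
13 | [(2R,3S)-5-(1,3-dioxolan-2-yl)-7-methoxy-2-[3-methoxy-4-(triisopropylsilyloxy)phenyl]-2,3-dihydro-1-benzofuran-3-yl]methanol | COc1cc([C@@H]2Oc3c(OC)cc(C4OCCO4)cc3[C@H]2CO)ccc1O[Si](C(C)C)(C(C)C)C(C)C | intermediate
14 | (2R,3S)-3-(hydroxymethyl)-7-methoxy-2-[3-methoxy-4-(triisopropylsilyloxy)phenyl]-2,3-dihydro-1-benzofuran-5-carbaldehyde | COc1cc([C@@H]2Oc3c(OC)cc(C=O)cc3[C@H]2CO)ccc1O[Si](C(C)C)(C(C)C)C(C)C | intermediate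
15 | (2R,3S)-3-[(tert-butyldimethylsilyloxy)methyl]-7-methoxy-2-[3-methoxy-4-(triisopropylsilyloxy)phenyl]-2,3-dihydro-1-benzofuran-5-carbaldehyde | COc1cc([C@@H]2Oc3c(OC)cc(C=O)cc3[C@H]2CO[Si](C)(C)C(C)(C)C)ccc1O[Si](C(C)C)(C(C)C)C(C)C | intermediate
16 | ethyl (E)-3-(BF)prop-2-enoate | COc1cc([C@@H]2Oc3c(OC)cc(/C=C/C(=O)OCC)cc3[C@H]2CO[Si](C)(C)C(C)(C)C)ccc1O[Si](C(C)C)(C(C)C)C(C)C | intermediate
17 | (E)-3-(BF)prop-2-en-1-ol | COc1cc([C@@H]2Oc3c(OC)cc(/C=C/CO)cc3[C@H]2CO[Si](C)(C)C(C)(C)C)ccc1O[Si](C(C)C)(C(C)C)C(C)C | intermediate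
18 | [(2R,3R)-3-(BF)oxiran-2-yl]methanol | COc1cc([C@@H]2Oc3c(OC)cc([C@H]4O[C@@H]4CO)cc3[C@H]2CO[Si](C)(C)C(C)(C)C)ccc1O[Si](C(C)C)(C(C)C)C(C)C | intermediate
19 | (2R,3S)-3-[2-bromo-4-(1,3-dioxolan-2-yl)-6-methoxyphenoxy]-3-(BF)propane-1,2-diol | COc1cc([C@@H]2Oc3c(OC)cc([C@H](Oc4c(OC)cc(C5OCCO5)cc4Br)[C@H](O)CO)cc3[C@H]2CO[Si](C)(C)C(C)(C)C)ccc1O[Si](C(C)C)(C(C)C)C(C)C | intermediate
20 | (2R,3S)-3-[2-bromo-4-(1,3-dioxolan-2-yl)-6-methoxyphenoxy]-2-hydroxy-3-(BF)propyl 4-methylbenzenesulfonate (sodium alkoxide in the flask) | COc1cc([C@@H]2Oc3c(OC)cc([C@H](Oc4c(OC)cc(C5OCCO5)cc4Br)[C@H](O)COS(=O)(=O)c4ccc(C)cc4)cc3[C@H]2CO[Si](C)(C)C(C)(C)C)ccc1O[Si](C(C)C)(C(C)C)C(C)C | intermediate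
21 | (2R)-2-[(S)-[2-bromo-4-(1,3-dioxolan-2-yl)-6-methoxyphenoxy](BF)methyl]oxirane | COc1cc([C@@H]2Oc3c(OC)cc([C@H](Oc4c(OC)cc(C5OCCO5)cc4Br)[C@H]4CO4)cc3[C@H]2CO[Si](C)(C)C(C)(C)C)ccc1O[Si](C(C)C)(C(C)C)C(C)C | intermediate
22 | aryllithium of 21 (lithium in place of bromine) | COc1cc([C@@H]2Oc3c(OC)cc([C@H](Oc4c(OC)cc(C5OCCO5)cc4[Li])[C@H]4CO4)cc3[C@H]2CO[Si](C)(C)C(C)(C)C)ccc1O[Si](C(C)C)(C(C)C)C(C)C | intermediate
23 | [(2R,3S)-2-(BF)-5-(1,3-dioxolan-2-yl)-7-methoxy-2,3-dihydro-1-benzofuran-3-yl]methanol | COc1cc([C@@H]2Oc3c(OC)cc([C@@H]4Oc5c(OC)cc(C6OCCO6)cc5[C@H]4CO)cc3[C@H]2CO[Si](C)(C)C(C)(C)C)ccc1O[Si](C(C)C)(C(C)C)C(C)C | intermediate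
24 | (2R,3S)-2-(BF)-3-(hydroxymethyl)-7-methoxy-2,3-dihydro-1-benzofuran-5-carbaldehyde | COc1cc([C@@H]2Oc3c(OC)cc([C@@H]4Oc5c(OC)cc(C=O)cc5[C@H]4CO)cc3[C@H]2CO[Si](C)(C)C(C)(C)C)ccc1O[Si](C(C)C)(C(C)C)C(C)C | intermediate
25 | ethyl (E)-3-[(2R,3S)-2-(BF)-3-(hydroxymethyl)-7-methoxy-2,3-dihydro-1-benzofuran-5-yl]prop-2-enoate | COc1cc([C@@H]2Oc3c(OC)cc([C@@H]4Oc5c(OC)cc(/C=C/C(=O)OCC)cc5[C@H]4CO)cc3[C@H]2CO[Si](C)(C)C(C)(C)C)ccc1O[Si](C(C)C)(C(C)C)C(C)C | intermediate
26 | (E)-3-[(2R,3S)-2-(BF)-3-(hydroxymethyl)-7-methoxy-2,3-dihydro-1-benzofuran-5-yl]prop-2-en-1-ol | COc1cc([C@@H]2Oc3c(OC)cc([C@@H]4Oc5c(OC)cc(/C=C/CO)cc5[C@H]4CO)cc3[C@H]2CO[Si](C)(C)C(C)(C)C)ccc1O[Si](C(C)C)(C(C)C)C(C)C | intermediate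
27 | (E)-3-[(2R,3S)-3-(hydroxymethyl)-2-[(2R,3S)-2-(4-hydroxy-3-methoxyphenyl)-3-(hydroxymethyl)-7-methoxy-2,3-dihydro-1-benzofuran-5-yl]-7-methoxy-2,3-dihydro-1-benzofuran-5-yl]prop-2-en-1-ol | COc1cc([C@@H]2Oc3c(OC)cc([C@@H]4Oc5c(OC)cc(/C=C/CO)cc5[C@H]4CO)cc3[C@H]2CO)ccc1O | target

Total step count: 20. Longest linear sequence: 19 steps (vanillin 3 to target 27, steps 2–20); step 1 is a one-step side branch whose product 2 is used in steps 6 and 14.

Steps most likely to fail

Step 16 (the same hazard exists in step 8). The aryllithium may be consumed by proton transfer from the doubly activated C2'–H, followed by rearrangement or elimination of the oxirane, or it may open the oxirane in the 6-endo mode at C9'. The fallback replaces the anionic closure by a radical one. It sets out from diol 19. Garegg–Samuelsson deoxygenation of the glycol (PPh3, I2, imidazole, toluene, 80 °C) should give 2-bromo-4-(1,3-dioxolan-2-yl)-6-methoxyphenyl (R)-1-(BF)prop-2-enyl ether F1 with the ether stereocentre unchanged. Bu3SnH and TEMPO (toluene, 80 °C) would then generate the aryl radical, which cyclises 5-exo-trig onto the vinyl group. The primary radical at C9' is trapped by TEMPO to give the trans-configured alkoxyamine 1-{[(2R,3S)-2-(BF)-5-(1,3-dioxolan-2-yl)-7-methoxy-2,3-dihydro-1-benzofuran-3-yl]methoxy}-2,2,6,6-tetramethylpiperidine F2; the trans isomer is expected because the C2' substituent prefers a pseudo-equatorial position in the cyclisation transition state. Zn dust in AcOH–THF–H2O should cleave the N–O bond and hydrolyse the dioxolane at the same time, so the route is rejoined at aldehyde 24.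

Step 13 (less so step 5). The titanium alkoxide may assist ionisation of the benzylic C–O bond of the p-alkoxyaryl epoxy alcohol during the reaction or work-up, which would erode yield and enantiomeric purity. The fallback replaces the titanium-mediated, hydroxyl-directed oxygen transfer by a metal-free chiral dioxirane (Shi epoxidation). Allylic alcohol 17 would be treated with the D-fructose-derived ketone 1,2:4,5-di-O-isopropylidene-β-D-erythro-2,3-hexodiulo-2,6-pyranose (30 mol%), 2KHSO5·KHSO4·K2SO4 and K2CO3 in MeCN–dimethoxymethane–aqueous buffer at 0 °C. This ketone is expected to give (R,R)-epoxides from trans-alkenes, so the route is rejoined directly at epoxy alcohol 18; no compound outside the list is made (F0).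

Step 14 (less so step 6). Attack by the hindered 2,6-disubstituted aryloxide may be slow enough for Payne rearrangement with attack at C1, or for ionisation at the benzylic carbon with loss of stereospecific inversion, to compete. The fallback moves the epoxide to the ester oxidation level, where there is no free hydroxyl group and the carbonyl group disfavours ionisation. It sets out from enoate 16. Epoxidation with the chiral dioxirane from the 4,5-di-O-acetyl analogue of the fructose-derived ketone (2KHSO5·KHSO4·K2SO4, NaHCO3, MeCN–H2O, 0 °C → rt) should give ethyl (2S,3R)-3-(BF)oxirane-2-carboxylate F3. The potassium aryloxide of 2 (K2CO3, DMF, 60 °C) should open it at C3 with inversion to ethyl (2S,3S)-3-[2-bromo-4-(1,3-dioxolan-2-yl)-6-methoxyphenoxy]-2-hydroxy-3-(BF)propanoate F4. Reduction of the α-hydroxy ester with NaBH4 in EtOH returns to the route at diol 19.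

Further compounds
F1 | step 16 | 2-bromo-4-(1,3-dioxolan-2-yl)-6-methoxyphenyl (R)-1-(BF)prop-2-enyl ether | COc1cc([C@@H]2Oc3c(OC)cc([C@H](Oc4c(OC)cc(C5OCCO5)cc4Br)C=C)cc3[C@H]2CO[Si](C)(C)C(C)(C)C)ccc1O[Si](C(C)C)(C(C)C)C(C)C
F2 | step 16 | 1-{[(2R,3S)-2-(BF)-5-(1,3-dioxolan-2-yl)-7-methoxy-2,3-dihydro-1-benzofuran-3-yl]methoxy}-2,2,6,6-tetramethylpiperidine | COc1cc([C@@H]2Oc3c(OC)cc([C@@H]4Oc5c(OC)cc(C6OCCO6)cc5[C@H]4CON4C(C)(C)CCCC4(C)C)cc3[C@H]2CO[Si](C)(C)C(C)(C)C)ccc1O[Si](C(C)C)(C(C)C)C(C)C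
F0 | step 13 | none | none
F3 | step 14 | ethyl (2S,3R)-3-(BF)oxirane-2-carboxylate | COc1cc([C@@H]2Oc3c(OC)cc([C@H]4O[C@@H]4C(=O)OCC)cc3[C@H]2CO[Si](C)(C)C(C)(C)C)ccc1O[Si](C(C)C)(C(C)C)C(C)C
F4 | step 14 | ethyl (2S,3S)-3-[2-bromo-4-(1,3-dioxolan-2-yl)-6-methoxyphenoxy]-2-hydroxy-3-(BF)propanoate | COc1cc([C@@H]2Oc3c(OC)cc([C@H](Oc4c(OC)cc(C5OCCO5)cc4Br)[C@H](O)C(=O)OCC)cc3[C@H]2CO[Si](C)(C)C(C)(C)C)ccc1O[Si](C(C)C)(C(C)C)C(C)C
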